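Assumption: the target SMILES has no stereocentre and no stereogenic double bond (the prenyl alkene is gem-dimethyl), and the aryl–CO axes are not configurationally stable. Pestalone E is therefore achiral and no step needs stereocontrol.

## Retrosynthetic overview
1. Pestalone E comes from a one-pot acidic unmasking of a tetra-MOM / dimethyl-acetal precursor; no base is used, so the Cannizzaro–Tishchenko lactone cannot form.
2. The aryl–prenyl bond is made last by ketone-directed C–H prenylation (the new step). Ring B keeps a nucleophilic C–H, so any SEAr after the union would hit the wrong ring, whereas chelation reaches only the one ortho C–H of ring A.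
3. The diaryl ketone comes from a 2-lithioresorcinol bis-MOM ether (ring B, directed ortho-metalation) and a methyl benzoate with a masked ortho-CHO (ring A).
4. Ring B comes from orcinol (MOM, NCS). Ring A comes from methyl 3,5-dihydroxybenzoate (Vilsmeier, MOM, acetal).
5. No ring is built, because both benzene rings are bought. The order is: decorate B, decorate A, join, prenylate, unmask.

## Route

Step 1
Reactants: 1 orcinol (5-methylbenzene-1,3-diol)
Product: 2 1,3-bis(methoxymethoxy)-5-methylbenzene
Conditions: MOMCl (2.5 equiv), i-Pr2NEt (3 equiv), CH2Cl2, 0 °C → rt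
Reagents that add atoms: chloromethyl methyl ether (MOMCl), COCCl
Why: Williamson-type O-alkylation of both phenols gives base-stable MOM acetals that later act as ortho-directing groups.

Step 2
Reactants: 2 1,3-bis(methoxymethoxy)-5-methylbenzene
Product: 3 2-chloro-1,5-bis(methoxymethoxy)-3-methylbenzene
Conditions: NCS (1.0 equiv), MeCN, rt → 50 °C
Reagents that add atoms: N-chlorosuccinimide, O=C1CCC(=O)N1Cl
Why: Electrophilic aromatic chlorination (SEAr) goes para to one OMOM group next to the methyl group (two sites, equivalent by symmetry), because the site between the two OMOM groups is shielded and neutral NCS leaves the MOM groups intact.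

Step 3
Reactants: 4 methyl 3,5-dihydroxybenzoate
Product: 6 methyl 2-formyl-3,5-dihydroxybenzoate, via aryl iminium chloride 5 (not isolated)
Conditions: POCl3 (1.3 equiv), DMF (1.5 equiv), MeCN, 0 °C → rt; then H2O, 50 °C
Reagents that add atoms: N,N-dimethylformamide, CN(C)C=O; water, O
Why: Vilsmeier–Haack formylation attacks the resorcinol position that is ortho to one OH and para to the other (next to the ester), as with resorcinol and orcinol, and hydrolysis of the iminium salt gives the aldehyde.

Step 4
Reactants: 6 methyl 2-formyl-3,5-dihydroxybenzoate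
Product: 7 methyl 2-formyl-3,5-bis(methoxymethoxy)benzoate
Conditions: MOMCl (3 equiv), i-Pr2NEt (4 equiv), CH2Cl2, 0 °C → reflux
Reagents that add atoms: chloromethyl methyl ether (MOMCl), COCCl
Why: Williamson-type O-alkylation with excess reagent and heat also protects the hydrogen-bonded OH next to the aldehyde.

Step 5
Reactants: 7 methyl 2-formyl-3,5-bis(methoxymethoxy)benzoate
Product: 8 methyl 2-(dimethoxymethyl)-3,5-bis(methoxymethoxy)benzoate
Conditions: HC(OMe)3 (5 equiv), PPTS (5 mol %), MeOH, 40 °C; Et3N quench
Reagents that add atoms: trimethyl orthoformate, COC(OC)OC (methanol, CO, as solvent and co-donor)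
Why: Acid-catalysed acetalisation is driven by the orthoformate as water scavenger, and PPTS is too weak to cleave aryl MOM ethers at this temperature.

Step 6
Reactants: 3 2-chloro-1,5-bis(methoxymethoxy)-3-methylbenzene; 8 methyl 2-(dimethoxymethyl)-3,5-bis(methoxymethoxy)benzoate
Product: 10 [3-chloro-2,6-bis(methoxymethoxy)-4-methylphenyl][2-(dimethoxymethyl)-3,5-bis(methoxymethoxy)phenyl]methanone, via aryllithium 9 (not isolated)
Conditions: 3, n-BuLi (1.05 equiv), THF, 0 °C, 1 h; then 8 (0.9 equiv), −78 °C → rt; H2O
Reagents that add atoms: n-butyllithium, [Li]CCCC (lithium only in intermediate 9)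
Why: Directed ortho-metalation places lithium between the two OMOM groups (the chloride has no ortho hydrogen, so no aryne forms), and nucleophilic acyl substitution on the ester stops at the tri-ortho-substituted ketone, which is too hindered for a second addition.

Step 7
Reactants: 10 [3-chloro-2,6-bis(methoxymethoxy)-4-methylphenyl][2-(dimethoxymethyl)-3,5-bis(methoxymethoxy)phenyl]methanone; 11 3-methylbuta-1,2-diene (1,1-dimethylallene)
Product: 12 [3-chloro-2,6-bis(methoxymethoxy)-4-methylphenyl][2-(dimethoxymethyl)-3,5-bis(methoxymethoxy)-6-(3-methylbut-2-en-1-yl)phenyl]methanone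
Conditions: [Ir(cod)2]BArF4 (7.5 mol %), rac-BINAP (7.5 mol %), 2,6-di-tert-butyl-4-methylpyridine (10 mol %), 11 (5 equiv), THF, sealed tube, 110 °C
Reagents that add atoms: 3-methylbuta-1,2-diene (11), CC(C)=C=C
Why: Proposed new method: ketone-directed, cationic-Ir(I)-catalysed ortho-C–H prenylation of a diaryl ketone with 1,1-dimethylallene; ring B stands perpendicular and has no ortho C–H, so the C=O can lie in the plane of ring A and bind [Ir(BINAP)]+; the single ortho C–H, helped by the flanking OMOM oxygen as in Murai-type reactions of m-alkoxyaryl ketones, adds oxidatively to give a five-membered aryl–Ir(III)–H chelate; the allene inserts into Ir–H with H going to its central carbon to give an η3-1,1-dimethylallyl complex; C–C reductive elimination at the unsubstituted allyl terminus, favoured by relief of strain, gives only the linear prenyl arene with no by-product; the more nucleophilic C–H bonds (ring B C5–H, ring A C4–H) lie outside the chelate, and the masked aldehyde cannot decarbonylate; the closest known reaction types are the Ir-catalysed amide-directed C–H prenylation of benzamides with this allene and Murai-type or cationic-Ir ketone-directed hydroarylation of alkenes and alkynes, neither of which has been shown for allenes on ketones or for closing a tetra-ortho-substituted benzophenone.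

Step 8
Reactants: 12 [3-chloro-2,6-bis(methoxymethoxy)-4-methylphenyl][2-(dimethoxymethyl)-3,5-bis(methoxymethoxy)-6-(3-methylbut-2-en-1-yl)phenyl]methanone
Product: 13 pestalone E, 2-(3-chloro-2,6-dihydroxy-4-methylbenzoyl)-4,6-dihydroxy-3-(3-methylbut-2-en-1-yl)benzaldehyde
Conditions: HCl (1 M) in MeOH/H2O 9:1, 40 °C, Ar
Reagents that add atoms: water, O
Why: Acid-catalysed acetal hydrolysis and transacetalisation removes the four phenolic MOM groups (formaldehyde is trapped by MeOH) and the electron-rich benzaldehyde acetal under conditions routinely tolerated by ortho-prenylphenols, and the absence of base avoids the lactone rearrangement.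

## Compound list
1 | orcinol (5-methylbenzene-1,3-diol) | Cc1cc(O)cc(O)c1 | starting material
2 | 1,3-bis(methoxymethoxy)-5-methylbenzene | Cc1cc(OCOC)cc(OCOC)c1 | intermediate
3 | 2-chloro-1,5-bis(methoxymethoxy)-3-methylbenzene | Cc1cc(OCOC)cc(OCOC)c1Cl | intermediate
4 | methyl 3,5-dihydroxybenzoate | COC(=O)c1cc(O)cc(O)c1 | starting material
5 | [2,4-dihydroxy-6-(methoxycarbonyl)benzylidene]dimethyliminium chloride (not isolated) | COC(=O)c1cc(O)cc(O)c1C=[N+](C)C.[Cl-] | intermediate
6 | methyl 2-formyl-3,5-dihydroxybenzoate | COC(=O)c1cc(O)cc(O)c1C=O | intermediate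
7 | methyl 2-formyl-3,5-bis(methoxymethoxy)benzoate | COC(=O)c1cc(OCOC)cc(OCOC)c1C=O | intermediate
8 | methyl 2-(dimethoxymethyl)-3,5-bis(methoxymethoxy)benzoate | COC(=O)c1cc(OCOC)cc(OCOC)c1C(OC)OC | intermediate
9 | [3-chloro-2,6-bis(methoxymethoxy)-4-methylphenyl]lithium (not isolated) | Cc1cc(OCOC)c([Li])c(OCOC)c1Cl | intermediate
10 | [3-chloro-2,6-bis(methoxymethoxy)-4-methylphenyl][2-(dimethoxymethyl)-3,5-bis(methoxymethoxy)phenyl]methanone | COC(OC)c1c(OCOC)cc(OCOC)cc1C(=O)c1c(OCOC)cc(C)c(Cl)c1OCOC | intermediate
11 | 3-methylbuta-1,2-diene (1,1-dimethylallene) | CC(C)=C=C | starting material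
12 | [3-chloro-2,6-bis(methoxymethoxy)-4-methylphenyl][2-(dimethoxymethyl)-3,5-bis(methoxymethoxy)-6-(3-methylbut-2-en-1-yl)phenyl]methanone | COC(OC)c1c(OCOC)cc(OCOC)c(CC=C(C)C)c1C(=O)c1c(OCOC)cc(C)c(Cl)c1OCOC | intermediate
13 | pestalone E (achiral) | CC(C)=CCc1c(O)cc(O)c(C=O)c1C(=O)c1c(O)cc(C)c(Cl)c1O | target

## Step count
- Total step count: 8.
- Longest linear sequence: 6 (4 → 6 → 7 → 8 → 10 → 12 → 13).

## Three steps most likely to fail

**Step 7 (new method).**
- Risks: the C–H bond is flanked on both sides. The ketone must turn into the plane of ring A against the acetal. The cationic iridium could ionise an acetal.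
- The fallback uses known chemistry and brings the prenyl group in before the union. It sets out from 7 and comes back at 13.
- NBS in MeCN brominates 7 at the position para to an OMOM group, the usual site for 2,4-dialkoxybenzaldehydes. This gives methyl 2-bromo-6-formyl-3,5-bis(methoxymethoxy)benzoate F1.
- Stille coupling with tributyl(3-methylbut-2-en-1-yl)stannane (Pd(PPh3)4, DMF, 100 °C) gives methyl 2-formyl-3,5-bis(methoxymethoxy)-6-(3-methylbut-2-en-1-yl)benzoate F2.
- NaBH4 in MeOH reduces the aldehyde, and the alkoxide closes onto the ester. This gives 4,6-bis(methoxymethoxy)-7-(3-methylbut-2-en-1-yl)-2-benzofuran-1(3H)-one F3.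
- Aryllithium 9 opens the tied-back lactone carbonyl at −78 °C. This gives [3-chloro-2,6-bis(methoxymethoxy)-4-methylphenyl][2-(hydroxymethyl)-3,5-bis(methoxymethoxy)-6-(3-methylbut-2-en-1-yl)phenyl]methanone F4.
- Dess–Martin periodinane with NaHCO3 gives 2-[3-chloro-2,6-bis(methoxymethoxy)-4-methylbenzoyl]-4,6-bis(methoxymethoxy)-3-(3-methylbut-2-en-1-yl)benzaldehyde F5. The conditions of step 8 then turn F5 into 13.

**Step 6.**
- Risk: a 2,6-disubstituted aryllithium may add only sluggishly to an ester that sits next to a bulky acetal.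
- The fallback replaces acyl substitution by aldehyde addition and oxidation. It sets out from 8 and comes back at 10.
- LiAlH4 in THF at 0 °C with basic work-up gives [2-(dimethoxymethyl)-3,5-bis(methoxymethoxy)phenyl]methanol F6.
- MnO2 in CH2Cl2 gives 2-(dimethoxymethyl)-3,5-bis(methoxymethoxy)benzaldehyde F7.
- Aryllithium 9 adds at −78 °C to give racemic [3-chloro-2,6-bis(methoxymethoxy)-4-methylphenyl][2-(dimethoxymethyl)-3,5-bis(methoxymethoxy)phenyl]methanol F8.
- Dess–Martin periodinane with NaHCO3 oxidises F8 to 10.

**Step 8.**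
- Risks: Brønsted acid may cyclise the ortho-prenylphenol to a chroman. Released formaldehyde may attack the free resorcinol rings. The free keto aldehyde is prone to rearrange.
- The fallback exchanges the protecting groups, so the free prenylphenol never meets acid. It sets out from 12 and comes back at 13.
- TESOTf and 2,2′-bipyridyl in CH2Cl2 (0 °C → rt, then water) convert the aryl MOM ethers directly into silyl ethers and free the aldehyde under non-acidic conditions. This gives 2-[3-chloro-4-methyl-2,6-bis(triethylsilyloxy)benzoyl]-3-(3-methylbut-2-en-1-yl)-4,6-bis(triethylsilyloxy)benzaldehyde F9.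
- Et3N·3HF in THF at 0 °C desilylates F9 to 13.

## Further compounds
F1 | step 7 | methyl 2-bromo-6-formyl-3,5-bis(methoxymethoxy)benzoate | COC(=O)c1c(Br)c(OCOC)cc(OCOC)c1C=O
F2 | step 7 | methyl 2-formyl-3,5-bis(methoxymethoxy)-6-(3-methylbut-2-en-1-yl)benzoate | COC(=O)c1c(CC=C(C)C)c(OCOC)cc(OCOC)c1C=O
F3 | step 7 | 4,6-bis(methoxymethoxy)-7-(3-methylbut-2-en-1-yl)-2-benzofuran-1(3H)-one | O=C1OCc2c(OCOC)cc(OCOC)c(CC=C(C)C)c12
F4 | step 7 | [3-chloro-2,6-bis(methoxymethoxy)-4-methylphenyl][2-(hydroxymethyl)-3,5-bis(methoxymethoxy)-6-(3-methylbut-2-en-1-yl)phenyl]methanone | OCc1c(OCOC)cc(OCOC)c(CC=C(C)C)c1C(=O)c1c(OCOC)cc(C)c(Cl)c1OCOC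
F5 | step 7 | 2-[3-chloro-2,6-bis(methoxymethoxy)-4-methylbenzoyl]-4,6-bis(methoxymethoxy)-3-(3-methylbut-2-en-1-yl)benzaldehyde | O=Cc1c(OCOC)cc(OCOC)c(CC=C(C)C)c1C(=O)c1c(OCOC)cc(C)c(Cl)c1OCOC
F6 | step 6 | [2-(dimethoxymethyl)-3,5-bis(methoxymethoxy)phenyl]methanol | COC(OC)c1c(CO)cc(OCOC)cc1OCOC
F7 | step 6 | 2-(dimethoxymethyl)-3,5-bis(methoxymethoxy)benzaldehyde | COC(OC)c1c(C=O)cc(OCOC)cc1OCOC
F8 | step 6 | [3-chloro-2,6-bis(methoxymethoxy)-4-methylphenyl][2-(dimethoxymethyl)-3,5-bis(methoxymethoxy)phenyl]methanol (racemic) | COC(OC)c1c(OCOC)cc(OCOC)cc1C(O)c1c(OCOC)cc(C)c(Cl)c1OCOC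
F9 | step 8 | 2-[3-chloro-4-methyl-2,6-bis(triethylsilyloxy)benzoyl]-3-(3-methylbut-2-en-1-yl)-4,6-bis(triethylsilyloxy)benzaldehyde | O=Cc1c(O[Si](CC)(CC)CC)cc(O[Si](CC)(CC)CC)c(CC=C(C)C)c1C(=O)c1c(O[Si](CC)(CC)CC)cc(C)c(Cl)c1O[Si](CC)(CC)CC
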